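**Retrosynthetic overview**
- Both (Z)-2-alkyl-2-enoic acids come from Still–Gennari olefinations; the last step is hydrolysis of the two methyl esters.
- Furan-side enoate: C=C disconnection to 3-(furan-3-yl)propanal and a main-chain phosphonoacetate, made by alkylating the phosphonoacetate with a primary iodide.
- Other enoate: C=C disconnection to a main-chain aldehyde and a homoprenyl phosphonoacetate; the (E)-trisubstituted alkene comes from a Johnson–Claisen rearrangement of an isopropenyl carbinol.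
- Stereocentre: (R)-4-isopropenyl-δ-valerolactone from a rhodium-catalysed asymmetric conjugate addition to 5,6-dihydro-2H-pyran-2-one; its carbonyl arm and its O-alkyl arm become the two chains.
- Rings: none is built. The furan is bought in as furan-3-carbaldehyde, and the six-membered lactone ring of the starting material is opened in step 3.

Assumption: the SMILES is read as the 2Z,6E,9R,12Z isomer of the trideca-2,6-dienedioic acid named below.

**Step 1**
Reactants: 1 5,6-dihydro-2H-pyran-2-one; 2 potassium trifluoro(prop-1-en-2-yl)borate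
Product: 3 (4R)-4-(prop-1-en-2-yl)oxan-2-one
Conditions: [Rh(cod)2]PF6 (3 mol %; cod = cycloocta-1,5-diene), (R)-BINAP (3.3 mol %; (R)-2,2'-bis(diphenylphosphino)-1,1'-binaphthyl), 2 (2 equiv), toluene/H2O 20:1, 105 °C
Reagents that add atoms: potassium trifluoro(prop-1-en-2-yl)borate (2), [K+].C=C(C)[B-](F)(F)F
Why: Rhodium-catalysed asymmetric 1,4-addition (Hayashi–Miyaura type): the (R)-BINAP–rhodium alkenyl species inserts the lactone C=C on one enantioface, in the same sense as in arylations of cyclohexenone, and protonation of the rhodium enolate by water releases the R-configured β-isopropenyl lactone.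

**Step 2**
Reactants: 3 (4R)-4-(prop-1-en-2-yl)oxan-2-one
Product: 4 (4R)-4-(prop-1-en-2-yl)oxan-2-ol (anomer mixture)
Conditions: i-Bu2AlH (1.1 equiv), CH2Cl2, −78 °C; aq. potassium sodium tartrate work-up
Reagents that add atoms: none
Why: Partial reduction of a δ-lactone: the aluminium lactolate is stable at −78 °C and gives the lactol on work-up; the stereocentre is not involved and the anomeric centre is inconsequential.

**Step 3**
Reactants: 4 (4R)-4-(prop-1-en-2-yl)oxan-2-ol; 5 prop-1-en-2-ylmagnesium bromide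
Product: 6 (5R)-2-methyl-5-(prop-1-en-2-yl)hept-1-ene-3,7-diol (both C3 epimers)
Conditions: CH2=C(CH3)MgBr (3.5 equiv), THF, 0 °C → rt; aqueous work-up
Reagents that add atoms: prop-1-en-2-ylmagnesium bromide (5), C=C(C)[Mg]Br
Why: Grignard addition to the open hydroxy-aldehyde form of the lactol (the first equivalent is consumed by the lactol O–H); the new carbinol centre forms without control but is destroyed in step 4.

**Step 4**
Reactants: 6 (5R)-2-methyl-5-(prop-1-en-2-yl)hept-1-ene-3,7-diol; 7 triethyl orthoacetate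
Product: 10 ethyl (4E,7S)-9-hydroxy-4-methyl-7-(prop-1-en-2-yl)non-4-enoate, via mixed orthoester ketene acetal 8 (not isolated), via orthoester-capped rearranged ester 9 (not isolated)
Conditions: MeC(OEt)3 (10 equiv), EtCO2H (0.1 equiv), 140 °C, EtOH distilled off; evaporate; then EtOH, pyridinium p-toluenesulfonate (cat.), rt
Reagents that add atoms: triethyl orthoacetate (7), CC(OCC)(OCC)OCC
Why: Johnson–Claisen (orthoester Claisen) rearrangement through a chair transition state with the carbinol substituent equatorial gives the (E)-trisubstituted alkene, while the primary hydroxyl is masked in situ as a mixed orthoester and released by acid-catalysed exchange with ethanol; the stereocentre is untouched (the descriptor becomes S only because the CIP ranking of the two arms changes).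

**Step 5**
Reactants: 10 ethyl (4E,7S)-9-hydroxy-4-methyl-7-(prop-1-en-2-yl)non-4-enoate
Product: 11 ethyl (4E,7S)-9-iodo-4-methyl-7-(prop-1-en-2-yl)non-4-enoate
Conditions: I2 (1.3 equiv), PPh3 (1.3 equiv), imidazole (2 equiv), CH2Cl2, 0 °C → rt
Reagents that add atoms: iodine, [I][I]
Why: Appel-type iodination (Garegg–Samuelsson conditions): SN2 displacement of the alkoxyphosphonium by iodide at the unhindered primary carbon leaves the ester and the alkenes untouched.

**Step 6**
Reactants: 11 ethyl (4E,7S)-9-iodo-4-methyl-7-(prop-1-en-2-yl)non-4-enoate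
Product: 12 (4E,7S)-9-iodo-4-methyl-7-(prop-1-en-2-yl)non-4-enal
Conditions: i-Bu2AlH (1.05 equiv), CH2Cl2, −78 °C; aq. potassium sodium tartrate work-up
Reagents that add atoms: none
Why: Partial ester reduction: the tetrahedral aluminium hemiacetal persists at −78 °C and gives the aldehyde only on work-up, and a primary alkyl iodide is inert to i-Bu2AlH at this temperature.

**Step 7**
Reactants: 13 methyl 2-[bis(2,2,2-trifluoroethoxy)phosphoryl]acetate; 14 5-bromo-2-methylpent-2-ene
Product: 16 methyl 2-[bis(2,2,2-trifluoroethoxy)phosphoryl]-6-methylhept-5-enoate (racemic), via sodium phosphonoacetate carbanion 15 (not isolated)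
Conditions: 13 (1.5 equiv), NaH (1.4 equiv), DMF, 0 °C; then 14 (1.0 equiv), NaI (0.1 equiv), 50 °C
Reagents that add atoms: 5-bromo-2-methylpent-2-ene (14), CC(C)=CCCBr
Why: SN2 C-alkylation of the stabilised phosphonoacetate carbanion with the homoallylic bromide (iodide catalysis), the excess of carbanion limiting dialkylation; the new centre is racemic and is lost in step 8.

**Step 8**
Reactants: 12 (4E,7S)-9-iodo-4-methyl-7-(prop-1-en-2-yl)non-4-enal; 16 methyl 2-[bis(2,2,2-trifluoroethoxy)phosphoryl]-6-methylhept-5-enoate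
Product: 18 methyl (2Z,6E,9S)-11-iodo-6-methyl-2-(4-methylpent-3-en-1-yl)-9-(prop-1-en-2-yl)undeca-2,6-dienoate, via potassium carbanion of the homoprenyl phosphonate 17 (not isolated)
Conditions: 16 (1.3 equiv), KN(SiMe3)2 (1.25 equiv), 18-crown-6 (4 equiv), THF, −78 °C; then 12, −78 °C, 2 h
Reagents that add atoms: methyl 2-[bis(2,2,2-trifluoroethoxy)phosphoryl]-6-methylhept-5-enoate (16), COC(=O)C(CCC=C(C)C)P(=O)(OCC(F)(F)F)OCC(F)(F)F
Why: Still–Gennari variant of the Horner–Wadsworth–Emmons olefination: the electron-poor trifluoroethyl phosphonate with a dissociated potassium counter-ion eliminates under kinetic control and places the aldehyde-derived chain cis to CO2Me (Z), while the alkyl iodide is untouched at −78 °C.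

**Step 9**
Reactants: 18 methyl (2Z,6E,9S)-11-iodo-6-methyl-2-(4-methylpent-3-en-1-yl)-9-(prop-1-en-2-yl)undeca-2,6-dienoate; 13 methyl 2-[bis(2,2,2-trifluoroethoxy)phosphoryl]acetate
Product: 20 dimethyl (2Z,6E,9R)-12-[bis(2,2,2-trifluoroethoxy)phosphoryl]-6-methyl-2-(4-methylpent-3-en-1-yl)-9-(prop-1-en-2-yl)trideca-2,6-dienedioate (both C12 epimers), via potassium phosphonoacetate carbanion 19 (not isolated)
Conditions: 13 (3 equiv), KN(SiMe3)2 (2.8 equiv), THF, 0 °C; then 18 (1 equiv) in DMF, 55 °C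
Reagents that add atoms: methyl 2-[bis(2,2,2-trifluoroethoxy)phosphoryl]acetate (13), COC(=O)CP(=O)(OCC(F)(F)F)OCC(F)(F)F
Why: SN2 alkylation of an excess of the soft potassium phosphonoacetate carbanion, generated with a non-nucleophilic amide base, by the unhindered primary iodide; the hindered trisubstituted enoate is not a competent Michael acceptor, and the new phosphonate-bearing centre is destroyed in step 12.

**Step 10**
Reactants: 21 furan-3-carbaldehyde; 22 2-(triphenyl-λ5-phosphanylidene)acetaldehyde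
Product: 23 (2E)-3-(furan-3-yl)prop-2-enal
Conditions: 22 (1.05 equiv), toluene, 80 °C
Reagents that add atoms: 2-(triphenyl-λ5-phosphanylidene)acetaldehyde (22), O=CC=P(c1ccccc1)(c1ccccc1)c1ccccc1
Why: Wittig olefination with a stabilised formyl ylide, which gives the E enal.

**Step 11**
Reactants: 23 (2E)-3-(furan-3-yl)prop-2-enal
Product: 24 3-(furan-3-yl)propanal
Conditions: diethyl 2,6-dimethyl-1,4-dihydropyridine-3,5-dicarboxylate (Hantzsch ester, 1.1 equiv), dibenzylammonium trifluoroacetate (5 mol %), THF, rt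
Reagents that add atoms: none
Why: Organocatalytic iminium transfer hydrogenation: the Hantzsch ester delivers hydride to the β-carbon of the iminium ion, so only the conjugated C=C is reduced and the furan and the aldehyde survive.

**Step 12**
Reactants: 20 dimethyl (2Z,6E,9R)-12-[bis(2,2,2-trifluoroethoxy)phosphoryl]-6-methyl-2-(4-methylpent-3-en-1-yl)-9-(prop-1-en-2-yl)trideca-2,6-dienedioate; 24 3-(furan-3-yl)propanal
Product: 26 dimethyl (2Z,6E,9R,12Z)-12-[3-(furan-3-yl)propylidene]-6-methyl-2-(4-methylpent-3-en-1-yl)-9-(prop-1-en-2-yl)trideca-2,6-dienedioate, via potassium carbanion of the main-chain phosphonate 25 (not isolated)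
Conditions: KN(SiMe3)2 (0.98 equiv), 18-crown-6 (4 equiv), THF, −78 °C; then 24 (1.5 equiv), −78 → −40 °C
Reagents that add atoms: 3-(furan-3-yl)propanal (24), O=CCCc1ccoc1
Why: Second Still–Gennari olefination: the α-alkylated trifluoroethyl phosphonate carbanion adds to the unhindered aldehyde and eliminates under kinetic control, putting the 2-(furan-3-yl)ethyl group cis to CO2Me (Z); a slight deficit of base leaves the first enoate and the stereocentre untouched.

**Step 13**
Reactants: 26 dimethyl (2Z,6E,9R,12Z)-12-[3-(furan-3-yl)propylidene]-6-methyl-2-(4-methylpent-3-en-1-yl)-9-(prop-1-en-2-yl)trideca-2,6-dienedioate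
Product: 27 (2Z,6E,9R,12Z)-12-[3-(furan-3-yl)propylidene]-6-methyl-2-(4-methylpent-3-en-1-yl)-9-(prop-1-en-2-yl)trideca-2,6-dienedioic acid (CNP0235727.1)
Conditions: LiOH·H2O (10 equiv), THF/MeOH/H2O 3:1:1, 45 °C; then 1 M HCl to pH 3, 0 °C
Reagents that add atoms: lithium hydroxide, [Li+].[OH-]
Why: Saponification (acyl–oxygen cleavage by hydroxide) of both hindered methyl esters, followed by brief cold acidification that spares the furan and the isopropenyl group; the mechanism involves neither the stereocentre nor the alkene geometries.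

**Compound list**
1 | 5,6-dihydro-2H-pyran-2-one | O=C1C=CCCO1 | starting material
2 | potassium trifluoro(prop-1-en-2-yl)borate | [K+].C=C(C)[B-](F)(F)F | starting material
3 | (4R)-4-(prop-1-en-2-yl)oxan-2-one | C=C(C)[C@@H](CC1=O)CCO1 | intermediate
4 | (4R)-4-(prop-1-en-2-yl)oxan-2-ol, anomer mixture | C=C(C)[C@@H](CC1O)CCO1 | intermediate
5 | prop-1-en-2-ylmagnesium bromide | C=C(C)[Mg]Br | starting material
6 | (5R)-2-methyl-5-(prop-1-en-2-yl)hept-1-ene-3,7-diol, both C3 epimers | C=C(C)[C@@H](CC(O)C(C)=C)CCO | intermediate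
7 | triethyl orthoacetate (1,1,1-triethoxyethane) | CC(OCC)(OCC)OCC | starting material
8 | (5R)-7-(1,1-diethoxyethoxy)-3-[(1-ethoxyethenyl)oxy]-2-methyl-5-(prop-1-en-2-yl)hept-1-ene (not isolated) | C=C(C)[C@@H](CC(OC(=C)OCC)C(C)=C)CCOC(C)(OCC)OCC | intermediate
9 | ethyl (4E,7S)-9-(1,1-diethoxyethoxy)-4-methyl-7-(prop-1-en-2-yl)non-4-enoate (not isolated) | C=C(C)[C@@H](C/C=C(\C)CCC(=O)OCC)CCOC(C)(OCC)OCC | intermediate
10 | ethyl (4E,7S)-9-hydroxy-4-methyl-7-(prop-1-en-2-yl)non-4-enoate | C=C(C)[C@@H](C/C=C(\C)CCC(=O)OCC)CCO | intermediate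
11 | ethyl (4E,7S)-9-iodo-4-methyl-7-(prop-1-en-2-yl)non-4-enoate | C=C(C)[C@@H](C/C=C(\C)CCC(=O)OCC)CCI | intermediate
12 | (4E,7S)-9-iodo-4-methyl-7-(prop-1-en-2-yl)non-4-enal | C=C(C)[C@@H](C/C=C(\C)CCC=O)CCI | intermediate
13 | methyl 2-[bis(2,2,2-trifluoroethoxy)phosphoryl]acetate | COC(=O)CP(=O)(OCC(F)(F)F)OCC(F)(F)F | starting material
14 | 5-bromo-2-methylpent-2-ene | CC(C)=CCCBr | starting material
15 | sodium carbanion of 13 (not isolated) | [Na+].COC(=O)[CH-]P(=O)(OCC(F)(F)F)OCC(F)(F)F | intermediate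
16 | methyl 2-[bis(2,2,2-trifluoroethoxy)phosphoryl]-6-methylhept-5-enoate, racemic | COC(=O)C(CCC=C(C)C)P(=O)(OCC(F)(F)F)OCC(F)(F)F | intermediate
17 | potassium carbanion of 16 at C2 (not isolated) | [K+].COC(=O)[C-](CCC=C(C)C)P(=O)(OCC(F)(F)F)OCC(F)(F)F | intermediate
18 | methyl (2Z,6E,9S)-11-iodo-6-methyl-2-(4-methylpent-3-en-1-yl)-9-(prop-1-en-2-yl)undeca-2,6-dienoate | C=C(C)[C@@H](C/C=C(\C)CC/C=C(/CCC=C(C)C)C(=O)OC)CCI | intermediate
19 | potassium carbanion of 13 (not isolated) | [K+].COC(=O)[CH-]P(=O)(OCC(F)(F)F)OCC(F)(F)F | intermediate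
20 | dimethyl (2Z,6E,9R)-12-[bis(2,2,2-trifluoroethoxy)phosphoryl]-6-methyl-2-(4-methylpent-3-en-1-yl)-9-(prop-1-en-2-yl)trideca-2,6-dienedioate, both C12 epimers | C=C(C)[C@@H](C/C=C(\C)CC/C=C(/CCC=C(C)C)C(=O)OC)CCC(C(=O)OC)P(=O)(OCC(F)(F)F)OCC(F)(F)F | intermediate
21 | furan-3-carbaldehyde | O=Cc1ccoc1 | starting material
22 | 2-(triphenyl-λ5-phosphanylidene)acetaldehyde | O=CC=P(c1ccccc1)(c1ccccc1)c1ccccc1 | starting material
23 | (2E)-3-(furan-3-yl)prop-2-enal | O=C/C=C/c1ccoc1 | intermediate
24 | 3-(furan-3-yl)propanal | O=CCCc1ccoc1 | intermediate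
25 | potassium carbanion of 20 at C12 (not isolated) | [K+].C=C(C)[C@@H](C/C=C(\C)CC/C=C(/CCC=C(C)C)C(=O)OC)CC[C-](C(=O)OC)P(=O)(OCC(F)(F)F)OCC(F)(F)F | intermediate
26 | dimethyl (2Z,6E,9R,12Z)-12-[3-(furan-3-yl)propylidene]-6-methyl-2-(4-methylpent-3-en-1-yl)-9-(prop-1-en-2-yl)trideca-2,6-dienedioate | C=C(C)[C@@H](C/C=C(\C)CC/C=C(/CCC=C(C)C)C(=O)OC)CC/C(=C/CCc1ccoc1)C(=O)OC | intermediate
27 | (2Z,6E,9R,12Z)-12-[3-(furan-3-yl)propylidene]-6-methyl-2-(4-methylpent-3-en-1-yl)-9-(prop-1-en-2-yl)trideca-2,6-dienedioic acid | C=C(C)[C@@H](C/C=C(\C)CC/C=C(/CCC=C(C)C)C(=O)O)CC/C(=C/CCc1ccoc1)C(=O)O | target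

**Step count and risks**

Total step count: 13. Longest linear sequence: 10 steps (steps 1–6, 8, 9, 12 and 13; 1 → 3 → 4 → 6 → 10 → 11 → 12 → 18 → 20 → 26 → 27).

The three steps most likely to fail:

Step 1 (asymmetric conjugate addition). An α-substituted alkenyl boron reagent adding to a lactone may give a low yield or an insufficient ee. The fallback sets out from 1 and 5 and comes back at 4. Copper-catalysed conjugate addition of 5 to 1 (CuBr·SMe2 10 mol %, Me3SiCl, THF, −78 °C) gives racemic 4-(prop-1-en-2-yl)oxan-2-one F1. LiAlH4 (THF, 0 °C) opens it to the achiral 3-(prop-1-en-2-yl)pentane-1,5-diol F2. Enantiotopos-selective monoacetylation with a lipase (vinyl acetate, i-Pr2O, rt; the enzyme is chosen by screening for the required arm) gives (3S)-5-hydroxy-3-(prop-1-en-2-yl)pentyl acetate F3. Dess–Martin oxidation (CH2Cl2, NaHCO3) gives (3R)-5-oxo-3-(prop-1-en-2-yl)pentyl acetate F4. K2CO3 in MeOH at 0 °C removes the acetate, and the hydroxy aldehyde closes to lactol 4. The stereocentre is then set by desymmetrisation of a prochiral diol instead of by asymmetric catalysis on the lactone.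

Step 4 (Johnson–Claisen on the unprotected diol). The free primary hydroxyl may lead to mixed acetate or orthoester products or to oligomeric esters. The fallback sets out from 6 and comes back at 10. Selective silylation of the primary hydroxyl (TBSCl, imidazole, CH2Cl2, 0 °C) gives (3RS,5R)-7-[(tert-butyldimethylsilyl)oxy]-2-methyl-5-(prop-1-en-2-yl)hept-1-en-3-ol F5. The same orthoester Claisen conditions (MeC(OEt)3, EtCO2H cat., 140 °C) then give ethyl (4E,7S)-9-[(tert-butyldimethylsilyl)oxy]-4-methyl-7-(prop-1-en-2-yl)non-4-enoate F6. Bu4NF in THF at 0 °C releases 10.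

Step 9 (alkylation of the trifluoroethyl phosphonoacetate with the elaborate iodide). Dialkylation, elimination or slow conversion are possible, and this step also governs the Z-selectivity reached in step 12. The fallback reverses the polarity; it sets out from 18 (with 13 and 24) and comes back at 26, so it replaces steps 9 and 12. Deprotonation of 13 (NaH, THF, 0 °C) and bromination with N-bromosuccinimide gives methyl 2-[bis(2,2,2-trifluoroethoxy)phosphoryl]-2-bromoacetate F7. Olefination of 24 with F7 (KN(SiMe3)2, 18-crown-6, THF, −78 °C) gives methyl (2E)-2-bromo-5-(furan-3-yl)pent-2-enoate F8, the ester again ending cis to the aldehyde-derived chain. Zinc insertion into 18 (Zn dust, LiCl, THF, 40 °C) gives [(3S,5E,9Z)-10-(methoxycarbonyl)-6,14-dimethyl-3-(prop-1-en-2-yl)pentadeca-5,9,13-trien-1-yl]zinc iodide F9. Negishi coupling of F9 with F8 (Pd(PPh3)4 5 mol %, THF, 50 °C) proceeds with retention at the alkenyl bromide and gives 26.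

**Further compounds**
F1 | step 1 | racemic 4-(prop-1-en-2-yl)oxan-2-one | C=C(C)C1CCOC(=O)C1
F2 | step 1 | 3-(prop-1-en-2-yl)pentane-1,5-diol | C=C(C)C(CCO)CCO
F3 | step 1 | (3S)-5-hydroxy-3-(prop-1-en-2-yl)pentyl acetate | C=C(C)[C@@H](CCO)CCOC(C)=O
F4 | step 1 | (3R)-5-oxo-3-(prop-1-en-2-yl)pentyl acetate | C=C(C)[C@@H](CC=O)CCOC(C)=O
F5 | step 4 | (3RS,5R)-7-[(tert-butyldimethylsilyl)oxy]-2-methyl-5-(prop-1-en-2-yl)hept-1-en-3-ol | C=C(C)[C@@H](CC(O)C(C)=C)CCO[Si](C)(C)C(C)(C)C
F6 | step 4 | ethyl (4E,7S)-9-[(tert-butyldimethylsilyl)oxy]-4-methyl-7-(prop-1-en-2-yl)non-4-enoate | C=C(C)[C@@H](C/C=C(\C)CCC(=O)OCC)CCO[Si](C)(C)C(C)(C)C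
F7 | step 9 | methyl 2-[bis(2,2,2-trifluoroethoxy)phosphoryl]-2-bromoacetate | COC(=O)C(Br)P(=O)(OCC(F)(F)F)OCC(F)(F)F
F8 | step 9 | methyl (2E)-2-bromo-5-(furan-3-yl)pent-2-enoate | COC(=O)/C(Br)=C\CCc1ccoc1
F9 | step 9 | [(3S,5E,9Z)-10-(methoxycarbonyl)-6,14-dimethyl-3-(prop-1-en-2-yl)pentadeca-5,9,13-trien-1-yl]zinc iodide | C=C(C)[C@@H](C/C=C(\C)CC/C=C(/CCC=C(C)C)C(=O)OC)CC[Zn]I
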